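**Retrosynthetic overview**

- The target is the 2,15-diacetate of a labd-7-ene-2,3,15-triol. The acetates go on last (primary C15–OH and equatorial C2–OH react, the axial C3–OH beside C4 does not). The C20 methyl comes from an angular ester, and the C7–C8 alkene from a C7 ketone.
- Structural feature used: in ring B (C5–C10) the fusion bond C5–C10 and the bond C8–C9 lie opposite each other, and C1–C4 of ring A (cis-2,3-diol, gem-dimethyl C4) form a four-atom bridge from C10 to C5. One [4+2] of an acyclic 1,7,9-decatriene therefore closes rings A and B together.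
- The triene is assembled by Still–Gennari olefination (C9=C10) of a citronellol-derived aldehyde with an α-substituted phosphonoacetate. The 2-silyloxy diene (C5–C8) is made last, from a C5 aldehyde, by Horner–Wadsworth–Emmons reaction and enol silylation.
- The tether C1–C5 comes from (S)-glyceraldehyde acetonide by anti-selective reverse prenylation (C3–C4), acetonide transposition to O2/O3, and triflate alkylation at C1.

Key step: step 14

Remarks: labdane numbering (C1–C20) is used for every carbon that ends up in the target. The C8 configuration drawn for 22 and 23 is the one the cycloaddition should give; it is erased in step 16.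

**Route**

Step 1
Reactants: 1 (S)-2,2-dimethyl-1,3-dioxolane-4-carbaldehyde; 2 prenyl bromide
Product: 4 (1R)-1-[(4S)-2,2-dimethyl-1,3-dioxolan-4-yl]-2,2-dimethylbut-3-en-1-ol, via prenylzinc bromide 3 (not isolated)
Conditions: Zn dust, THF/sat. aq. NH4Cl, 0 °C to rt
Reagents that add atoms: none
Why: Barbier-type allylation in which the allylic zinc reagent adds through its γ-carbon (six-membered transition state) to give the reverse-prenyl adduct, and Felkin–Anh attack anti to the dioxolane oxygen should set the new carbinol centre (C3) anti to C2.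

Step 2
Reactants: 4
Product: 5 (2S,3R)-4,4-dimethylhex-5-ene-1,2,3-triol
Conditions: AcOH/H2O (4:1), 40 °C
Reagents that add atoms: none
Why: Acid hydrolysis of the terminal acetonide; no other acid-labile group is present and no stereocentre is touched.

Step 3
Reactants: 5
Product: 6 (2S,3R)-1-[(tert-butyldiphenylsilyl)oxy]-4,4-dimethylhex-5-ene-2,3-diol
Conditions: TBDPSCl (1.05 equiv), imidazole, CH2Cl2, 0 °C
Reagents that add atoms: tert-butyl(chloro)diphenylsilane, CC(C)(C)[Si](Cl)(c1ccccc1)c1ccccc1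
Why: Silylation with a bulky chlorosilane is selective for the primary hydroxyl over the two secondary ones, one of which is neopentyl.

Step 4
Reactants: 6
Product: 7 tert-butyl{[(4S,5R)-2,2-dimethyl-5-(2-methylbut-3-en-2-yl)-1,3-dioxolan-4-yl]methoxy}diphenylsilane
Conditions: 2,2-dimethoxypropane, PPTS (cat.), CH2Cl2, rt
Reagents that add atoms: 2,2-dimethoxypropane, COC(C)(C)OC
Why: Acid-catalysed transacetalisation closes the cis-dioxolane on the only free diol (O2/O3) with retention at both carbons.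

Step 5
Reactants: 7
Product: 8 [(4S,5R)-2,2-dimethyl-5-(2-methylbut-3-en-2-yl)-1,3-dioxolan-4-yl]methanol
Conditions: Bu4NF, THF, 0 °C to rt
Reagents that add atoms: none
Why: Fluoride-induced desilylation frees the C1 hydroxyl and leaves the acetonide and the vinyl group alone.

Step 6
Reactants: 8
Product: 9 [(4S,5R)-2,2-dimethyl-5-(2-methylbut-3-en-2-yl)-1,3-dioxolan-4-yl]methyl trifluoromethanesulfonate
Conditions: Tf2O, 2,6-lutidine, CH2Cl2, −78 °C; cold aqueous work-up, used at once
Reagents that add atoms: trifluoromethanesulfonic anhydride, O=S(=O)(OS(=O)(=O)C(F)(F)F)C(F)(F)F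
Why: O-Sulfonylation of a primary alcohol; the β-oxygen suppresses ionisation, so the triflate should be stable enough to handle cold.

Step 7
Reactants: 9; 10 methyl bis(2,2,2-trifluoroethyl)phosphonoacetate
Product: 11 methyl 2-[bis(2,2,2-trifluoroethoxy)phosphoryl]-3-[(4S,5R)-2,2-dimethyl-5-(2-methylbut-3-en-2-yl)-1,3-dioxolan-4-yl]propanoate (both epimers at the phosphonate carbon)
Conditions: 10 (1.5 equiv), NaH, THF/DMF, 0 °C; then 9, 0 °C to rt
Reagents that add atoms: none
Why: SN2 C-alkylation of the stabilised phosphonoacetate carbanion, for which the triflate leaving group compensates the rate-retarding β-oxygen at C1, with excess anion to limit dialkylation; the new centre (C10) becomes sp2 in step 10.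

Step 8
Reactants: 12 (S)-citronellol
Product: 13 tert-butyl{[(3S)-3,7-dimethyloct-6-en-1-yl]oxy}dimethylsilane
Conditions: TBSCl, imidazole, CH2Cl2, rt
Reagents that add atoms: tert-butyl(chloro)dimethylsilane, CC(C)(C)[Si](C)(C)Cl
Why: Standard silyl protection of the primary alcohol that becomes C15–O.

Step 9
Reactants: 13
Product: 15 (4S)-6-[(tert-butyldimethylsilyl)oxy]-4-methylhexanal, via ozonide 14 (not isolated)
Conditions: O3, CH2Cl2, −78 °C; then PPh3, −78 °C to rt
Reagents that add atoms: ozone, [O-][O+]=O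
Why: Ozonolysis with reductive work-up cleaves the trisubstituted alkene to the aldehyde (future C9); the C13 stereocentre is remote and untouched.

Step 10
Reactants: 11; 15
Product: 16 methyl (2Z,6S)-8-[(tert-butyldimethylsilyl)oxy]-2-{[(4S,5R)-2,2-dimethyl-5-(2-methylbut-3-en-2-yl)-1,3-dioxolan-4-yl]methyl}-6-methyloct-2-enoate
Conditions: KN(SiMe3)2, 18-crown-6, THF, −78 °C; then 15
Reagents that add atoms: none
Why: Still–Gennari olefination, in which fast elimination from the electron-poor trifluoroethyl phosphonate adduct under dissociating conditions should give the kinetic (Z)-trisubstituted enoate with C11 cis to the ester.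

Step 11
Reactants: 16
Product: 18 methyl (2Z,6S)-8-[(tert-butyldimethylsilyl)oxy]-2-{[(4S,5R)-2,2-dimethyl-5-(2-methyl-1-oxopropan-2-yl)-1,3-dioxolan-4-yl]methyl}-6-methyloct-2-enoate, via ozonide 17 (not isolated)
Conditions: O3 (1 equiv, Sudan Red 7B as end-point indicator), CH2Cl2, −78 °C; then PPh3
Reagents that add atoms: ozone, [O-][O+]=O
Why: Chemoselective ozonolysis, since electrophilic ozone attacks the isolated monosubstituted vinyl group much faster than the conjugated, electron-poor trisubstituted enoate.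

Step 12
Reactants: 18; 19 diethyl (2-oxobutyl)phosphonate
Product: 20 methyl (2Z,6S)-8-[(tert-butyldimethylsilyl)oxy]-2-({(4S,5R)-2,2-dimethyl-5-[(3E)-2-methyl-5-oxohept-3-en-2-yl]-1,3-dioxolan-4-yl}methyl)-6-methyloct-2-enoate
Conditions: Ba(OH)2·8H2O, THF/H2O (40:1), rt
Reagents that add atoms: none
Why: Horner–Wadsworth–Emmons reaction of a β-keto phosphonate with a non-enolisable, α-quaternary aldehyde under mild hydroxide conditions should give the (E)-enone (C5=C6) without touching the hindered (Z)-enoate.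

Step 13
Reactants: 20
Product: 21 methyl (2Z,6S)-8-[(tert-butyldimethylsilyl)oxy]-2-({(4S,5R)-5-[(3E,5Z)-5-[(tert-butyldimethylsilyl)oxy]-2-methylhepta-3,5-dien-2-yl]-2,2-dimethyl-1,3-dioxolan-4-yl}methyl)-6-methyloct-2-enoate
Conditions: TBSOTf, Et3N, CH2Cl2, −78 to 0 °C
Reagents that add atoms: tert-butyldimethylsilyl trifluoromethanesulfonate, CC(C)(C)[Si](C)(C)OS(=O)(=O)C(F)(F)F
Why: Soft enolisation and O-silylation of the ethyl ketone, where only C8 carries acidic hydrogens (C4 is quaternary) and the (Z)-enol ether, with the methyl trans to the vinyl group, avoids A(1,3) strain.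

Step 14
Reactants: 21
Product: 22 methyl 7,15-bis[(tert-butyldimethylsilyl)oxy]-2,3-(isopropylidenedioxy)labd-6-en-20-oate (trans-fused; C2, C3, C5, C9, C10 and C13 arranged as in the target with the ester in place of the C20 methyl; 8-methyl cis to C11 and to the ester)
Conditions: PhMe (0.01 M), BHT (cat.), base-washed sealed tube, 180 °C
Reagents that add atoms: none
Why: A concerted, asynchronous thermal [4+2] cycloaddition in which C8, the β-carbon of the silyl enol ether, bonds to C9, the β-carbon of the enoate, ahead of C5–C10; the closest known reaction type is the type 1 intramolecular Diels–Alder reaction of 1,7,9-decatrienes carrying an ester on the internal dienophile carbon. Ring B (C5–C10) closes by the cycloaddition itself and ring A (C10, C1–C5) closes as the fused ring spanned by the four-atom tether across the new C5–C10 bond. Suprafacial addition to the (Z)-enoate fixes C11 cis to the ester at C9/C10, and the (Z)-enol ether, whose methyl points outward, places the 8-methyl cis to C11 (this centre is lost later). The trans ring fusion at C5/C10 follows from the transition state with the ester endo and the tether anti. The sense relative to C2/C3 follows from a chair-like tether in which O2 is equatorial and O3 axial (anti to the axial C4 methyl), because the other chair would put O2 axial against both the axial C4 methyl and the ester. The step therefore needs trans over cis fusion and one diene face, and these are secured by the endo preference of the conjugating ester, the gem-dimethyl group (reactive rotamer) and the cis-fused dioxolane.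

Step 15
Reactants: 22
Product: 23 methyl 15-[(tert-butyldimethylsilyl)oxy]-2,3-(isopropylidenedioxy)-7-oxolabdan-20-oate (configuration as in 22)
Conditions: Bu4NF (1.1 equiv), AcOH (1.2 equiv), THF, −20 °C
Reagents that add atoms: none
Why: Buffered fluoride cleaves the silyl enol ether far faster than the primary alkyl silyl ether, and the enolate is protonated at C6, so no stereocentre is affected.

Step 16
Reactants: 23
Product: 24 methyl 15-[(tert-butyldimethylsilyl)oxy]-2,3-(isopropylidenedioxy)-7-{[(trifluoromethyl)sulfonyl]oxy}labd-7-en-20-oate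
Conditions: Tf2O, 2,6-di-tert-butyl-4-methylpyridine, CH2Cl2, 0 °C to rt
Reagents that add atoms: trifluoromethanesulfonic anhydride, O=S(=O)(OS(=O)(=O)C(F)(F)F)C(F)(F)F
Why: O-Triflation of the ketone with a hindered pyridine base should favour the more substituted C7=C8 enol triflate, helped by release of the 1,3-diaxial contact between the 8-methyl and the ester.

Step 17
Reactants: 24
Product: 25 methyl 15-[(tert-butyldimethylsilyl)oxy]-2,3-(isopropylidenedioxy)labd-7-en-20-oate
Conditions: Pd(OAc)2 (5 mol %), PPh3, Bu3N, HCO2H, DMF, 60 °C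
Reagents that add atoms: none
Why: Palladium-catalysed formate reduction of a vinyl triflate (oxidative addition, decarboxylation of formate, reductive elimination) replaces the triflate by hydrogen without moving the C7=C8 double bond.

Step 18
Reactants: 25
Product: 26 15-[(tert-butyldimethylsilyl)oxy]-2,3-(isopropylidenedioxy)labd-7-en-20-ol
Conditions: LiAlH4, THF, 0 °C to rt
Reagents that add atoms: none
Why: Hydride reduction of the hindered angular ester to the neopentyl alcohol; silyl ether, acetonide and alkene are inert.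

Step 19
Reactants: 26
Product: 27 15-[(tert-butyldimethylsilyl)oxy]-2,3-(isopropylidenedioxy)labd-7-en-20-al
Conditions: Dess–Martin periodinane, CH2Cl2, rt
Reagents that add atoms: none
Why: Dess–Martin oxidation of a primary alcohol to a non-enolisable aldehyde, so over-oxidation and epimerisation are not an issue.

Step 20
Reactants: 27
Product: 29 tert-butyl{[2,3-(isopropylidenedioxy)labd-7-en-15-yl]oxy}dimethylsilane, via hydrazone 28 (not isolated)
Conditions: N2H4·H2O (excess), EtOH, 80 °C; then KOtBu, PhMe, 110 °C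
Reagents that add atoms: none
Why: Wolff–Kishner reduction (hydrazone formation, then base-induced loss of N2), the classical conversion of an angular aldehyde into the angular methyl, run in the alkoxide/toluene variant so that the silyl ether should survive.

Step 21
Reactants: 29
Product: 30 (2S,3R,5S,9R,10S,13S)-labd-7-ene-2,3,15-triol
Conditions: 1 M aq. HCl/THF (1:4), rt
Reagents that add atoms: none
Why: Dilute acid hydrolyses the acetonide and the primary silyl ether in one operation, and the trisubstituted alkene should tolerate it at room temperature.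

Step 22
Reactants: 30
Product: 31 (2S,3R,5S,9R,10S,13S)-3-hydroxylabd-7-ene-2,15-diyl diacetate (CNP0144124.1)
Conditions: Ac2O (2.2 equiv), pyridine, CH2Cl2, 0 °C to rt
Reagents that add atoms: acetic anhydride, CC(=O)OC(C)=O
Why: Selective acylation, since the primary C15–OH and the equatorial C2–OH react much faster than the axial C3–OH flanked by the C4 gem-dimethyl group.

**Compound list**

1 | (S)-2,2-dimethyl-1,3-dioxolane-4-carbaldehyde | O=C[C@@H]1COC(C)(C)O1 | starting material
2 | prenyl bromide (1-bromo-3-methylbut-2-ene) | CC(C)=CCBr | starting material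
3 | prenylzinc bromide | CC(C)=CC[Zn]Br | intermediate
4 | (1R)-1-[(4S)-2,2-dimethyl-1,3-dioxolan-4-yl]-2,2-dimethylbut-3-en-1-ol | C=CC(C)(C)[C@@H](O)[C@@H]1COC(C)(C)O1 | intermediate
5 | (2S,3R)-4,4-dimethylhex-5-ene-1,2,3-triol | C=CC(C)(C)[C@@H](O)[C@@H](O)CO | intermediate
6 | (2S,3R)-1-[(tert-butyldiphenylsilyl)oxy]-4,4-dimethylhex-5-ene-2,3-diol | C=CC(C)(C)[C@@H](O)[C@@H](O)CO[Si](c1ccccc1)(c1ccccc1)C(C)(C)C | intermediate
7 | tert-butyl{[(4S,5R)-2,2-dimethyl-5-(2-methylbut-3-en-2-yl)-1,3-dioxolan-4-yl]methoxy}diphenylsilane | C=CC(C)(C)[C@H]1OC(C)(C)O[C@H]1CO[Si](c2ccccc2)(c2ccccc2)C(C)(C)C | intermediate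
8 | [(4S,5R)-2,2-dimethyl-5-(2-methylbut-3-en-2-yl)-1,3-dioxolan-4-yl]methanol | C=CC(C)(C)[C@H]1OC(C)(C)O[C@H]1CO | intermediate
9 | [(4S,5R)-2,2-dimethyl-5-(2-methylbut-3-en-2-yl)-1,3-dioxolan-4-yl]methyl trifluoromethanesulfonate | C=CC(C)(C)[C@H]1OC(C)(C)O[C@H]1COS(=O)(=O)C(F)(F)F | intermediate
10 | methyl bis(2,2,2-trifluoroethyl)phosphonoacetate | COC(=O)CP(=O)(OCC(F)(F)F)OCC(F)(F)F | starting material
11 | methyl 2-[bis(2,2,2-trifluoroethoxy)phosphoryl]-3-[(4S,5R)-2,2-dimethyl-5-(2-methylbut-3-en-2-yl)-1,3-dioxolan-4-yl]propanoate | C=CC(C)(C)[C@H]1OC(C)(C)O[C@H]1CC(C(=O)OC)P(=O)(OCC(F)(F)F)OCC(F)(F)F | intermediate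
12 | (S)-citronellol | OCC[C@@H](C)CCC=C(C)C | starting material
13 | tert-butyl{[(3S)-3,7-dimethyloct-6-en-1-yl]oxy}dimethylsilane | CC(C)(C)[Si](C)(C)OCC[C@@H](C)CCC=C(C)C | intermediate
14 | 3-{(3S)-5-[(tert-butyldimethylsilyl)oxy]-3-methylpentyl}-5,5-dimethyl-1,2,4-trioxolane | CC(C)(C)[Si](C)(C)OCC[C@@H](C)CCC1OOC(C)(C)O1 | intermediate
15 | (4S)-6-[(tert-butyldimethylsilyl)oxy]-4-methylhexanal | CC(C)(C)[Si](C)(C)OCC[C@@H](C)CCC=O | intermediate
16 | methyl (2Z,6S)-8-[(tert-butyldimethylsilyl)oxy]-2-{[(4S,5R)-2,2-dimethyl-5-(2-methylbut-3-en-2-yl)-1,3-dioxolan-4-yl]methyl}-6-methyloct-2-enoate | CC(C)(C)[Si](C)(C)OCC[C@@H](C)CC/C=C(\C(=O)OC)C[C@H](O1)[C@H](OC1(C)C)C(C)(C)C=C | intermediate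
17 | ozonide of 16 at the vinyl group (1,2,4-trioxolan-3-yl in place of vinyl) | CC(C)(C)[Si](C)(C)OCC[C@@H](C)CC/C=C(\C(=O)OC)C[C@H](O1)[C@H](OC1(C)C)C(C)(C)C2OOCO2 | intermediate
18 | methyl (2Z,6S)-8-[(tert-butyldimethylsilyl)oxy]-2-{[(4S,5R)-2,2-dimethyl-5-(2-methyl-1-oxopropan-2-yl)-1,3-dioxolan-4-yl]methyl}-6-methyloct-2-enoate | CC(C)(C)[Si](C)(C)OCC[C@@H](C)CC/C=C(\C(=O)OC)C[C@H](O1)[C@H](OC1(C)C)C(C)(C)C=O | intermediate
19 | diethyl (2-oxobutyl)phosphonate | CCC(=O)CP(=O)(OCC)OCC | starting material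
20 | methyl (2Z,6S)-8-[(tert-butyldimethylsilyl)oxy]-2-({(4S,5R)-2,2-dimethyl-5-[(3E)-2-methyl-5-oxohept-3-en-2-yl]-1,3-dioxolan-4-yl}methyl)-6-methyloct-2-enoate | CC(C)(C)[Si](C)(C)OCC[C@@H](C)CC/C=C(\C(=O)OC)C[C@H](O1)[C@H](OC1(C)C)C(C)(C)/C=C/C(=O)CC | intermediate
21 | methyl (2Z,6S)-8-[(tert-butyldimethylsilyl)oxy]-2-({(4S,5R)-5-[(3E,5Z)-5-[(tert-butyldimethylsilyl)oxy]-2-methylhepta-3,5-dien-2-yl]-2,2-dimethyl-1,3-dioxolan-4-yl}methyl)-6-methyloct-2-enoate | CC(C)(C)[Si](C)(C)OCC[C@@H](C)CC/C=C(\C(=O)OC)C[C@H](O1)[C@H](OC1(C)C)C(C)(C)/C=C/C(O[Si](C)(C)C(C)(C)C)=C/C | intermediate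
22 | methyl 7,15-bis[(tert-butyldimethylsilyl)oxy]-2,3-(isopropylidenedioxy)labd-6-en-20-oate (trans-fused, ester anti to the dioxolane oxygens, 8-methyl and C11 cis to the ester) | CC(C)(C)[Si](C)(C)OCC[C@@H](C)CC[C@@H]1[C@H](C)C(O[Si](C)(C)C(C)(C)C)=C[C@@H]2C(C)(C)[C@@H](O3)[C@@H](OC3(C)C)C[C@@]12C(=O)OC | intermediate
23 | methyl 15-[(tert-butyldimethylsilyl)oxy]-2,3-(isopropylidenedioxy)-7-oxolabdan-20-oate | CC(C)(C)[Si](C)(C)OCC[C@@H](C)CC[C@@H]1[C@H](C)C(=O)C[C@@H]2C(C)(C)[C@@H](O3)[C@@H](OC3(C)C)C[C@@]12C(=O)OC | intermediate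
24 | methyl 15-[(tert-butyldimethylsilyl)oxy]-2,3-(isopropylidenedioxy)-7-{[(trifluoromethyl)sulfonyl]oxy}labd-7-en-20-oate | CC(C)(C)[Si](C)(C)OCC[C@@H](C)CC[C@@H]1C(C)=C(OS(=O)(=O)C(F)(F)F)C[C@@H]2C(C)(C)[C@@H](O3)[C@@H](OC3(C)C)C[C@@]12C(=O)OC | intermediate
25 | methyl 15-[(tert-butyldimethylsilyl)oxy]-2,3-(isopropylidenedioxy)labd-7-en-20-oate | CC(C)(C)[Si](C)(C)OCC[C@@H](C)CC[C@@H]1C(C)=CC[C@@H]2C(C)(C)[C@@H](O3)[C@@H](OC3(C)C)C[C@@]12C(=O)OC | intermediate
26 | 15-[(tert-butyldimethylsilyl)oxy]-2,3-(isopropylidenedioxy)labd-7-en-20-ol | CC(C)(C)[Si](C)(C)OCC[C@@H](C)CC[C@@H]1C(C)=CC[C@@H]2C(C)(C)[C@@H](O3)[C@@H](OC3(C)C)C[C@@]12CO | intermediate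
27 | 15-[(tert-butyldimethylsilyl)oxy]-2,3-(isopropylidenedioxy)labd-7-en-20-al | CC(C)(C)[Si](C)(C)OCC[C@@H](C)CC[C@@H]1C(C)=CC[C@@H]2C(C)(C)[C@@H](O3)[C@@H](OC3(C)C)C[C@@]12C=O | intermediate
28 | hydrazone of aldehyde 27 | CC(C)(C)[Si](C)(C)OCC[C@@H](C)CC[C@@H]1C(C)=CC[C@@H]2C(C)(C)[C@@H](O3)[C@@H](OC3(C)C)C[C@@]12C=NN | intermediate
29 | tert-butyl{[2,3-(isopropylidenedioxy)labd-7-en-15-yl]oxy}dimethylsilane | CC(C)(C)[Si](C)(C)OCC[C@@H](C)CC[C@@H]1C(C)=CC[C@@H]2C(C)(C)[C@@H](O3)[C@@H](OC3(C)C)C[C@@]12C | intermediate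
30 | (2S,3R,5S,9R,10S,13S)-labd-7-ene-2,3,15-triol | OCC[C@@H](C)CC[C@@H]1C(C)=CC[C@@H]2C(C)(C)[C@@H](O)[C@@H](O)C[C@@]12C | intermediate
31 | (2S,3R,5S,9R,10S,13S)-3-hydroxylabd-7-ene-2,15-diyl diacetate (CNP0144124.1) | CC(=O)OCC[C@@H](C)CC[C@@H]1C(C)=CC[C@@H]2C(C)(C)[C@@H](O)[C@@H](OC(C)=O)C[C@@]12C | target

**Step count**

Total: 22 steps. Longest linear sequence: 20 steps (steps 1–7 and 10–22, from 1 to 31); the side-chain aldehyde 15 takes 2 steps (8 and 9).

**Steps most likely to fail**

1. Step 14 (cycloaddition). The trisubstituted (Z)-enoate is a weak dienophile, so the silyloxy diene may be lost to desilylation or ene pathways before ring closure. The ester may also direct endo too weakly, because the C11 chain must sit under the silyloxy-bearing C7, so cis-fused adduct may form.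
Fallback: change the activating group from ester to aldehyde, a much stronger dienophile handle that can also be complexed at low temperature. Setting out from 21, iBu2AlH (CH2Cl2, −78 °C) gives the (Z)-allylic alcohol F1, and Dess–Martin periodinane with pyridine gives the (Z)-enal F2. Cycloaddition of F2 (PhMe, 60–80 °C, or Me2AlCl, CH2Cl2, −78 °C) gives the C20 aldehyde adduct F3, and buffered Bu4NF/AcOH gives the keto aldehyde F4. NaClO2/NaH2PO4/2-methyl-2-butene gives the keto acid F5, and Me3SiCHN2 in MeOH/PhMe returns the route to ketone 23.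

2. Step 16 (enol triflate). Enolisation may go toward C6 instead of C8, which would put the alkene at C6–C7 after reduction, and the triflic acid salt may open the acetonide.
Fallback: remove the carbonyl through a carbene instead of an enol derivative. From 23, TsNHNH2 (EtOH, 50 °C) gives the C7 tosylhydrazone F6. Its sodium salt (NaH, 1 equiv) is heated in diglyme at 140 °C (aprotic Bamford–Stevens reaction), where 1,2-shift of the tertiary H8 should give the more substituted alkene. This comes back to the route at 25 and makes step 17 unnecessary.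

3. Step 7 (alkylation). Displacement at C1 may be slow next to the dioxolane oxygen, and the enolate oxygen may be alkylated, or a trifluoroethoxy group on phosphorus may be displaced, instead of C-alkylation.
Fallback: make the C1–C10 bond by condensation instead of substitution. From 8, Dess–Martin oxidation gives the cis-aldehyde F7, which must be kept cold and base-free to avoid epimerisation at C2. Knoevenagel condensation with 10 (TiCl4, N-methylmorpholine, THF, 0 °C) gives the alkylidene phosphonoacetate F8. Conjugate reduction with NaBH4 (EtOH, 0 °C) returns the route to 11.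

**Further compounds**

F1 | step 14 | (2Z)-allylic alcohol from 21 (CH2OH in place of the methyl ester) | CC(C)(C)[Si](C)(C)OCC[C@@H](C)CC/C=C(\CO)C[C@H](O1)[C@H](OC1(C)C)C(C)(C)/C=C/C(O[Si](C)(C)C(C)(C)C)=C/C
F2 | step 14 | (2Z)-enal from F1 | CC(C)(C)[Si](C)(C)OCC[C@@H](C)CC/C=C(\C=O)C[C@H](O1)[C@H](OC1(C)C)C(C)(C)/C=C/C(O[Si](C)(C)C(C)(C)C)=C/C
F3 | step 14 | 7,15-bis[(tert-butyldimethylsilyl)oxy]-2,3-(isopropylidenedioxy)labd-6-en-20-al | CC(C)(C)[Si](C)(C)OCC[C@@H](C)CC[C@@H]1[C@H](C)C(O[Si](C)(C)C(C)(C)C)=C[C@@H]2C(C)(C)[C@@H](O3)[C@@H](OC3(C)C)C[C@@]12C=O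
F4 | step 14 | 15-[(tert-butyldimethylsilyl)oxy]-2,3-(isopropylidenedioxy)-7-oxolabdan-20-al | CC(C)(C)[Si](C)(C)OCC[C@@H](C)CC[C@@H]1[C@H](C)C(=O)C[C@@H]2C(C)(C)[C@@H](O3)[C@@H](OC3(C)C)C[C@@]12C=O
F5 | step 14 | 15-[(tert-butyldimethylsilyl)oxy]-2,3-(isopropylidenedioxy)-7-oxolabdan-20-oic acid | CC(C)(C)[Si](C)(C)OCC[C@@H](C)CC[C@@H]1[C@H](C)C(=O)C[C@@H]2C(C)(C)[C@@H](O3)[C@@H](OC3(C)C)C[C@@]12C(=O)O
F6 | step 16 | C7 tosylhydrazone of ketone 23 | CC(C)(C)[Si](C)(C)OCC[C@@H](C)CC[C@@H]1[C@H](C)C(=NNS(=O)(=O)c4ccc(C)cc4)C[C@@H]2C(C)(C)[C@@H](O3)[C@@H](OC3(C)C)C[C@@]12C(=O)OC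
F7 | step 7 | (4R,5R)-2,2-dimethyl-5-(2-methylbut-3-en-2-yl)-1,3-dioxolane-4-carbaldehyde (cis) | C=CC(C)(C)[C@H]1OC(C)(C)O[C@H]1C=O
F8 | step 7 | methyl 2-[bis(2,2,2-trifluoroethoxy)phosphoryl]-3-[(4S,5R)-2,2-dimethyl-5-(2-methylbut-3-en-2-yl)-1,3-dioxolan-4-yl]prop-2-enoate (E/Z mixture) | C=CC(C)(C)[C@H]1OC(C)(C)O[C@H]1C=C(C(=O)OC)P(=O)(OCC(F)(F)F)OCC(F)(F)F
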